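**Retrosynthetic overview**
1. Target 12 ⇐ hydrogenolysis of bis-benzyl ether 11 ⇐ O-methylation of the chelated 2'-OH of 10 ⇐ bis-O-benzylation of triol 8; the 2'-OMe/4'-OH pattern is fixed only after the C–C bond is in place.
2. Key disconnection, C3'(ring A)–CH2: triol 8 ⇐ 2',4'-dihydroxydihydrochalcone 3 + o-quinone methide 7 (released from ammonium salt 6), a conjugate addition without protecting groups.
3. Enabling feature: in ring B the phenol oxygen sits on the carbon next to the CH2-bearing carbon, so "ring B + CH2" is a latent o-quinone methide (O=C–C=CH2). In ring A, C3' lies between O2' and O4', and the six-membered O2'–H···O=C chelate to the ketone on C1' fixes C3'=C4' as the enol double bond of O4', so C3' rather than C5' is the nucleophilic carbon.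
4. 3 ⇐ resorcinol 1 + 3-phenylpropanoic acid 2 (Friedel–Crafts acylation); 6 ⇐ Mannich base 4 + iodomethane 5.
5. No ring is constructed: all three benzene rings are bought (in 1, 2 and 4).

Key step: step 3

Remark: the target has no stereocentre; ring A is the ketone-bearing ring (C1' acyl, C2' OMe, C3' benzylic CH2, C4' OH), ring B is the 2-hydroxyphenyl ring, and 2-[(dimethylamino)methyl]phenol is taken as commercially available.

Step 1
Reactants: 1 resorcinol; 2 3-phenylpropanoic acid
Product: 3 1-(2,4-dihydroxyphenyl)-3-phenylpropan-1-one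
Conditions: BF3·OEt2 (solvent), 90 °C; then aq. NaOAc
Reagents that add atoms: 3-phenylpropanoic acid (2), O=C(O)CCc1ccccc1
Why: Nencki-type Friedel–Crafts C-acylation: the BF3-activated acid should acylate resorcinol at C4, ortho to one OH and para to the other, and the electron-withdrawing acyl group then deactivates the ring against a second acylation.

Step 2
Reactants: 4 2-[(dimethylamino)methyl]phenol; 5 iodomethane
Product: 6 (2-hydroxybenzyl)trimethylammonium iodide
Conditions: MeI (1.1 equiv), acetone, rt; filter the salt
Reagents that add atoms: iodomethane (5), CI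
Why: Menshutkin quaternisation: the tertiary amine is far more nucleophilic than the un-ionised phenol, so only nitrogen should be methylated and the salt should crystallise from the medium.

Step 3
Reactants: 3 1-(2,4-dihydroxyphenyl)-3-phenylpropan-1-one; 6 (2-hydroxybenzyl)trimethylammonium iodide
Product: 8 1-[2,4-dihydroxy-3-(2-hydroxybenzyl)phenyl]-3-phenylpropan-1-one, via o-quinone methide 7 (not isolated)
Conditions: K2CO3 (3 equiv), MeCN–H2O 9:1, N2, 80 °C; 3 in excess (2 equiv), 6 added in portions; then 1 M HCl
Reagents that add atoms: (2-hydroxybenzyl)trimethylammonium iodide (6), C[N+](C)(C)Cc1ccccc1O.[I-]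
Why: Carbonate deprotonates the phenol of 6 and the phenoxide expels NMe3 in a 1,4-elimination to give o-quinone methide 7, whose exocyclic CH2 is attacked in a conjugate (Michael) addition by C3' of the 4'-phenoxide of 3, after which a proton shift restores both aromatic rings. The closest known reaction type is the base-mediated C-(2-hydroxybenzyl)ation of phenols and 1,3-dicarbonyl compounds with Mannich-base methiodides, together with the nuclear C-alkylation, Mannich and Duff reactions of 2,4-dihydroxyaryl ketones, which go to the carbon between the two oxygens. No ring is closed and no stereocentre is formed. The step needs C3' over C5' and C over O: the O2'–H···O=C chelate fixes the C3'=C4' enolate double bond so that C3', which is also ortho to O2', is the nucleophilic carbon, and O-attack is reversible because the aryl 2-hydroxybenzyl ether re-expels the 4-acylphenoxide and drains to the C-adduct. Excess 3 and portionwise addition of 6 keep 7 dilute, which should suppress a second benzylation at C5' and self-condensation of 7.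

Step 4
Reactants: 8 1-[2,4-dihydroxy-3-(2-hydroxybenzyl)phenyl]-3-phenylpropan-1-one; 9 benzyl bromide
Product: 10 1-[4-(benzyloxy)-3-[2-(benzyloxy)benzyl]-2-hydroxyphenyl]-3-phenylpropan-1-one
Conditions: BnBr (2.1 equiv), K2CO3, acetone, reflux
Reagents that add atoms: benzyl bromide (9), BrCc1ccccc1
Why: Williamson ether synthesis with chemoselection by acidity and hydrogen bonding: K2CO3 in acetone ionises the 4'-OH and the ring-B OH, whereas the 2'-OH, held in the chelate to the ketone and flanked by the acyl and benzyl groups, should remain free.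

Step 5
Reactants: 10 1-[4-(benzyloxy)-3-[2-(benzyloxy)benzyl]-2-hydroxyphenyl]-3-phenylpropan-1-one; 5 iodomethane
Product: 11 1-[4-(benzyloxy)-3-[2-(benzyloxy)benzyl]-2-methoxyphenyl]-3-phenylpropan-1-one
Conditions: MeI (5 equiv), K2CO3, DMF, 60 °C
Reagents that add atoms: iodomethane (5), CI
Why: Williamson O-methylation of the one remaining, chelated phenol under more forcing dipolar aprotic conditions; K2CO3 is too weak to enolise the ketone, so C-methylation should not compete, and the benzyl ethers are inert.

Step 6
Reactants: 11 1-[4-(benzyloxy)-3-[2-(benzyloxy)benzyl]-2-methoxyphenyl]-3-phenylpropan-1-one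
Product: 12 1-[4-hydroxy-3-(2-hydroxybenzyl)-2-methoxyphenyl]-3-phenylpropan-1-one (target)
Conditions: H2 (1 atm), 10% Pd/C, EtOAc, rt
Reagents that add atoms: none
Why: Heterogeneous catalytic hydrogenolysis of the two aryl benzyl ethers; under neutral conditions at 1 atm the aryl ketone, the methyl ether and the diarylmethane CH2 should be untouched.

**Compound list**
1 | resorcinol (benzene-1,3-diol) | Oc1cccc(O)c1 | starting material
2 | 3-phenylpropanoic acid | O=C(O)CCc1ccccc1 | starting material
3 | 1-(2,4-dihydroxyphenyl)-3-phenylpropan-1-one | O=C(CCc1ccccc1)c1ccc(O)cc1O | intermediate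
4 | 2-[(dimethylamino)methyl]phenol | CN(C)Cc1ccccc1O | starting material
5 | iodomethane | CI | starting material
6 | (2-hydroxybenzyl)trimethylammonium iodide | C[N+](C)(C)Cc1ccccc1O.[I-] | intermediate
7 | o-quinone methide (6-methylidenecyclohexa-2,4-dien-1-one) | C=C1C=CC=CC1=O | intermediate
8 | 1-[2,4-dihydroxy-3-(2-hydroxybenzyl)phenyl]-3-phenylpropan-1-one | O=C(CCc1ccccc1)c1ccc(O)c(Cc2ccccc2O)c1O | intermediate
9 | benzyl bromide | BrCc1ccccc1 | starting material
10 | 1-[4-(benzyloxy)-3-[2-(benzyloxy)benzyl]-2-hydroxyphenyl]-3-phenylpropan-1-one | O=C(CCc1ccccc1)c1ccc(OCc2ccccc2)c(Cc2ccccc2OCc2ccccc2)c1O | intermediate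
11 | 1-[4-(benzyloxy)-3-[2-(benzyloxy)benzyl]-2-methoxyphenyl]-3-phenylpropan-1-one | COc1c(C(=O)CCc2ccccc2)ccc(OCc2ccccc2)c1Cc1ccccc1OCc1ccccc1 | intermediate
12 | 1-[4-hydroxy-3-(2-hydroxybenzyl)-2-methoxyphenyl]-3-phenylpropan-1-one | COc1c(C(=O)CCc2ccccc2)ccc(O)c1Cc1ccccc1O | target

**Step count**
Total steps: 6. Longest linear sequence: 5 (steps 1, 3, 4, 5, 6); step 2 is a one-step side branch.

**Three steps most likely to fail**

Step 3 (key step). The phenoxide may attack through C5' instead of C3', the product may be hydroxybenzylated a second time, or the quinone methide may self-condense. The fallback replaces quinone methide chemistry by an aryl halide cross-coupling and sets out from 3. Iodination with I2/HIO3 in aqueous ethanol should place iodine between the two hydroxyls and give 1-(2,4-dihydroxy-3-iodophenyl)-3-phenylpropan-1-one F1. Benzylation of the non-chelated 4'-OH (BnBr 1.05 equiv, K2CO3, acetone) should give 1-[4-(benzyloxy)-2-hydroxy-3-iodophenyl]-3-phenylpropan-1-one F2, and methylation of the chelated OH (MeI, K2CO3, DMF) should give 1-[4-(benzyloxy)-3-iodo-2-methoxyphenyl]-3-phenylpropan-1-one F3. Negishi coupling of F3 with [2-(benzyloxy)benzyl]zinc bromide F4 (from commercial 1-(benzyloxy)-2-(bromomethyl)benzene, Zn dust and LiCl in THF) under Pd(OAc)2/SPhos in THF at 50 °C should form the same C3'–CH2 bond. The fallback comes back to the route at 11, leaving only step 6.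

Step 5. Alkylation of the hydrogen-bonded, doubly flanked 2'-OH may be sluggish, and forcing it with stronger base invites enolate C-methylation next to the ketone. The fallback breaks the chelate by a temporary change of oxidation level and sets out from 10. NaBH4 in MeOH/THF should reduce the ketone to racemic 3-(benzyloxy)-2-[2-(benzyloxy)benzyl]-6-(1-hydroxy-3-phenylpropyl)phenol F5. The phenol, no longer chelated, should be methylated by MeI/K2CO3 in acetone at rt to racemic 1-[4-(benzyloxy)-3-[2-(benzyloxy)benzyl]-2-methoxyphenyl]-3-phenylpropan-1-ol F6. MnO2 in CH2Cl2 should re-oxidise the benzylic alcohol, and the fallback comes back to the route at 11.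

Step 4. Chemoselectivity among the three phenols may be lost, through incomplete benzylation of the ring-B OH or partial benzylation of the chelated 2'-OH. The fallback uses exhaustive alkylation followed by chelation-controlled dealkylation and sets out from 8. Excess BnBr/K2CO3 in DMF at 70 °C should give the tris-benzyl ether 1-[2,4-bis(benzyloxy)-3-[2-(benzyloxy)benzyl]phenyl]-3-phenylpropan-1-one F7. MgBr2·OEt2 in toluene/Et2O at reflux should then cleave only the benzyl ether ortho to the carbonyl, through a six-membered magnesium chelate, and the fallback comes back to the route at 10.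

**Further compounds**
F1 | step 3 | 1-(2,4-dihydroxy-3-iodophenyl)-3-phenylpropan-1-one | O=C(CCc1ccccc1)c1ccc(O)c(I)c1O
F2 | step 3 | 1-[4-(benzyloxy)-2-hydroxy-3-iodophenyl]-3-phenylpropan-1-one | O=C(CCc1ccccc1)c1ccc(OCc2ccccc2)c(I)c1O
F3 | step 3 | 1-[4-(benzyloxy)-3-iodo-2-methoxyphenyl]-3-phenylpropan-1-one | COc1c(C(=O)CCc2ccccc2)ccc(OCc2ccccc2)c1I
F4 | step 3 | [2-(benzyloxy)benzyl]zinc bromide | Br[Zn]Cc1ccccc1OCc1ccccc1
F5 | step 5 | 3-(benzyloxy)-2-[2-(benzyloxy)benzyl]-6-(1-hydroxy-3-phenylpropyl)phenol (racemic) | OC(CCc1ccccc1)c1ccc(OCc2ccccc2)c(Cc2ccccc2OCc2ccccc2)c1O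
F6 | step 5 | 1-[4-(benzyloxy)-3-[2-(benzyloxy)benzyl]-2-methoxyphenyl]-3-phenylpropan-1-ol (racemic) | COc1c(C(O)CCc2ccccc2)ccc(OCc2ccccc2)c1Cc1ccccc1OCc1ccccc1
F7 | step 4 | 1-[2,4-bis(benzyloxy)-3-[2-(benzyloxy)benzyl]phenyl]-3-phenylpropan-1-one | O=C(CCc1ccccc1)c1ccc(OCc2ccccc2)c(Cc2ccccc2OCc2ccccc2)c1OCc1ccccc1
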